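All runs are calculated for substances that don't exist; scatter was added.

At early times the larch run shows a specific rate, rate over [starting material], of 0.0513 h⁻¹, and the birch run, charged with half as much, shows 0.0469 h⁻¹ at the same reading, while the two readings at 7.1 h, taken at equal time and so as a rough figure, give an apparent order in [starting material] of 1.03.

| flask | starting material | product | time |
|---|---|---|---|
| larch | 0.800 M |  |  |
| alder | 0.480 M |  |  |
| birch | 0.400 M |  |  |
| oak | 0.800 M | 0.240 M |  |
| cedar | 0.800 M |  | 21 h |

- larch run (time / h: [product] / M): 1.2: 0.0497; 2.4: 0.0984; 3.5: 0.1451; 4.7: 0.1917; 5.9: 0.2362; 7.1: 0.2775
- alder run (time / h: [product] / M): 1.2: 0.0292; 2.4: 0.0616; 3.5: 0.0841; 4.7: 0.1069; 5.9: 0.1350; 7.1: 0.1589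
- birch run (time / h: [product] / M): 1.2: 0.0212; 2.4: 0.0450; 3.5: 0.0674; 4.7: 0.0941; 5.9: 0.1140; 7.1: 0.1355
- oak run (time / h: [product] / M): 1.2: 0.2976; 2.4: 0.3600; 3.5: 0.4137; 4.7: 0.4718; 5.9: 0.5247; 7.1: 0.5760

(readings scatter by 0.002 M)

* apparent order in [starting material] of the starting rate, round the charge of the larch run (the rate where two percent of its starting material have turned into product) (one fixed amount of product, the same in the runs compared)
* the alder run starts with 0.320 M less of starting material than the larch run, and with no product. Compared where both hold the same amount of starting material, once fifteen percent of what the alder run was charged with has turned into product, is the alder run faster, slower or alike (within a tenth)?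
* product in the cedar run at 21 h, as a share of the starting material charged

- Overall: starting material -> product.
- Constant volume, constant temperature.
- The analysis sees a species whether free or bound.
- An order is taken over about fifteen percent of the charge, up and down.

For whoever takes over the bench: the cedar run holds starting material turning into product, and the clock on it needs one more number. Between its first and last readings the oak run, seeded with product, stands at a mean [product] of 0.437 M and shows a specific rate of 0.0782 h⁻¹, which is more than the early figure. We read this as autocatalysis and write

rate = [starting material] × (0.0513 h⁻¹ + lift × [product]),

where the lift, the gain in specific rate per molar of product, comes to 0.0618 M⁻¹ h⁻¹. We assume the end state is complete conversion. For a charge C with no product at the start, the share x turned then follows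

ln[(1 + g x)/(1 − x)] = A t, with A = 0.0513 h⁻¹ + lift × C and g = lift × C/0.0513 h⁻¹.

For the cedar run, A = 0.101 h⁻¹, g = 0.964 and A t = 2.12, so at 21 h you will find x = 78.8% of the charge as product. Add no product to that flask, since the reckoning starts from none.

At equal starting material the alder run holds 0.0720 M of product and the larch run 0.392 M, so the alder run is slower, at 0.738 of the larch rate.

The forecast gave order 1, slower and 79%, with the caution “This assumes no reversibility or saturation appears later”.

The flask gives order 1.0, slower at a ratio of 0.71, and 81.9% in the cedar run.

    2 starting material ⇌ substrate dimer, settled at all times (3.610 M⁻¹)
    substrate dimer → product + starting material (0.1030 h⁻¹)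
    starting material → product (0.05220 h⁻¹)
    starting material + product → 2 product (0.1624 M⁻¹ h⁻¹)

The cedar run needs both routes: without the direct passing of starting material into product it reaches 64.8%, and without the step assisted by product 66.3%, against 81.9%. In the alder run our lift puts the turning of half its charge at 11.7 h, and that run reaches it at 11.2 h.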